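(The readings stem from a simulated flask with made-up constants; noise was put on by code.)

Following the target alone is the pitfall in these flasks. It climbs from 18.5 % in maple to 41.9 % in cedar, but the question is who leads, and side product B ends at 54.3 % and 42.4 % in those runs.

| setting | maple | cedar | Tuesday's | Saturday's |
|---|---|---|---|---|
| starting material | 0.20 M | 0.20 M | 0.20 M | 0.20 M |
| reagent | 2.5 equiv | 5.1 equiv | 4.00 equiv | 6.00 equiv |
| remark | run made earlier | run made earlier |  |  |
| time |  |  | 3.0 d | 3.0 d |

| run | time / d | target / % | starting material / % | side product A / % | intermediate B / % | side product B / % |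
|---|---|---|---|---|---|---|
| maple | 0.250 | 10.9 | 47.4 | 1.8 | 7.8 | 14.7 |
| maple | 0.417 | 14.8 | 28.4 | 5.0 | 11.1 | 28.4 |
| maple | 0.625 | 16.4 | 15.0 | 9.5 | 11.7 | 40.1 |
| maple | 1.04 | 17.1 | 4.2 | 17.8 | 8.4 | 50.5 |
| maple | 1.67 | 17.9 | 0.6 | 24.1 | 3.3 | 53.4 |
| maple | 3.00 | 18.5 | 0 | 27.9 | 0.3 | 54.3 |
| cedar | 0.500 | 39.2 | 3.5 | 6.8 | 8.3 | 39.8 |
| cedar | 1.04 | 41.5 | 0.1 | 12.2 | 3.2 | 42.5 |
| cedar | 1.67 | 42.0 | 0.3 | 15.0 | 0.9 | 42.3 |
| cedar | 2.08 | 41.4 | 0.2 | 15.7 | 0.3 | 42.3 |
| cedar | 2.50 | 41.3 | 0 | 15.8 | 0 | 43.0 |
| cedar | 3.00 | 41.9 | 0 | 15.8 | 0.2 | 42.4 |

(scatter of a reading: 0.3 percentage points)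

- in percentages every species weighs as the starting material in it: one side product B counts as two

- which of these there is most of at the end, counted by the starting material in it, Tuesday's (target / intermediate B / side product A / side product B)
- which of these there is most of at the end, counted by the starting material in it, Saturday's (target / intermediate B / side product A / side product B)
- how much there is at the end of the one of these that leads, in percent of the starting material charged: Tuesday's
- how much there is at the end of the one of these that leads, in percent of the starting material charged: Saturday's

Both runs have stopped moving. Maple, with less reagent than Tuesday's, holds 0.6 % starting material at 1.67 d, and cedar's two leaders stay flat from 1.04 d, so the last readings serve as ends.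

A first estimate draws a straight line in the charge, which puts Saturday's target at 50.0 %. But that line reaches the whole charge at 11.6 equiv, which is poor behaviour for two products sharing one charge.

A ratio has no such ceiling. The ratio of the end amounts, target over side product B, goes from 0.341 in maple to 0.988 in cedar, a power of 1.49 in the reagent charge. The crossing charge, the reagent at which the two end equal, then reads 5.14 equiv, and the ratio estimated for a flask near it, with starting material held at 0.20 M, is the charge over the crossing, raised to that power.

So Tuesday's lies below the crossing, with ratio 0.687, and Saturday's above it, with 1.26. Side product A over side product B falls with a power of −0.451, and the three shares must fill the charge. That gives side product B 47.5 % for Tuesday's and target 48.3 % for Saturday's.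

The objection is that Saturday's lies beyond cedar and two runs show no bend. With the power cut to 0.745, Saturday's target still leads, at 45.5 %, so the leader is firmer than the amount.

The forecast, which says of target “it rises steeply with reagent”, gives side product B at 47 % for Tuesday's and target at 48.5 % for Saturday's, a little apart from the reckoning here.

Tuesday's ends with side product B leading at 47.1 %, and Saturday's with target at 46.6 %.

    starting material + reagent → intermediate A (k = 0.240 L mol⁻¹ h⁻¹)
    intermediate A → intermediate B (k = 0.110 h⁻¹)
    reagent + intermediate A → target (k = 0.510 L mol⁻¹ h⁻¹)
    intermediate B → side product A (k = 0.0830 h⁻¹)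
    starting material + target → side product B (k = 1.80 L mol⁻¹ h⁻¹)

In Tuesday's, the step from starting material and target to side product B has >99.9 % of its turnover behind it at 1.50 d. Saturday's ratio comes to 1.18 against 1.26 from the crossing, and its target has moved by 6 points at 4.96 equiv, beside the crossing of 5.14 equiv. At 10.0 equiv the crossing rule gives 2.70, and that flask ends at 2.05, with target leading at 61.1 %.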